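The numbers in the tables were computed from invented constants; scatter was added.

Start from the leftover: add substrate and product in each reading of the two earlier runs, and what falls short of the charge is, on average, 5.57 µM in the south run and 6.50 µM in the north run. Read this as substrate held on the 10 µM of catalyst, and take the north figure as a rough reading, since it rests on small gaps between scattered numbers.

| flask | substrate | partner | free catalyst | temperature | remark | time |
|---|---|---|---|---|---|---|
| south | 0.50 mM | 1.2 mM | 10 µM | −5 °C | run made earlier |  |
| north | 2 mM | 1.2 mM | 10 µM | 25 °C | run made earlier |  |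
| Wednesday's | 1.0 mM | 1.20 mM | 10 µM | 0 °C |  | 2.0 min |
| Saturday's | 1.0 mM | 1.20 mM | 10 µM | 50 °C |  | 2.0 min |
| Sunday's | 1.0 mM | 1.20 mM | 10 µM | 25 °C |  | 2.0 min |

| run | time / s | product / % | substrate / % |
|---|---|---|---|
| south | 10.0 | 1.6 | 97.2 |
| south | 20.0 | 4.0 | 95.0 |
| south | 30.0 | 5.5 | 93.2 |
| south | 50.0 | 9.4 | 89.5 |
| south | 80.0 | 14.1 | 84.2 |
| south | 90.0 | 15.6 | 83.1 |
| south | 120 | 21.9 | 77.9 |
| north | 10.0 | 10.5 | 89.2 |
| north | 15.0 | 15.3 | 84.4 |
| north | 25.0 | 24.2 | 75.4 |
| north | 40.0 | 35.5 | 64.2 |

(scatter of a reading: 0.3 percentage points)

* the best flask by amount of product, in percent of the substrate charged; "all alike" if 1.5 percentage points covers them all (Wednesday's / Saturday's / Sunday's / all alike)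
* amount of product at the end, in percent of the substrate charged, Wednesday's
* amount of product at the end, in percent of the substrate charged, Saturday's
* amount of product at the end, in percent of the substrate charged, Sunday's

- the numbers in the tables scatter with a standard deviation of 0.3 percentage points

Sunday's stands at the temperature of the north run, so take from that run a held share of the catalyst of 65.0%, set roughly against its substrate charge, and a first rate of 21.0 µM/s. Treat the held catalyst as releasing at a steady pace, with the share following substrate as simple binding does, and two times come out. The passage time, 31.0 s, is what Sunday's charge takes at full hold. The tail time, 33.3 s, is the time in which the last substrate falls by a factor e once the catalyst has mostly let go, a pseudo-first-order stretch. Compute only the correction: subtract the passage time from the run and divide by the tail time, and Sunday's keeps 6.92% of its substrate, so my own figure for product is 93.1%. Wednesday's and Saturday's stand at other temperatures, so leave them to the forecast.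

The forecast named Sunday's as best, with 19% (16% to 23%) for Wednesday's, 65% (20% to 100%) for Saturday's and 98% (90% to 100%) for Sunday's, saying: “At 25 °C either reading gives about 1400 µM or more of capacity, so Sunday's essentially finishes.” My figure for Sunday's stands lower than that.

The flasks give 22.2% on Wednesday's, 82.2% on Saturday's and 88.2% on Sunday's, so the best is Sunday's.

    partner + free catalyst → catalyst intermediate A (k = 17000 /M/s, Ea = 13.0 kJ/mol)
    substrate + catalyst intermediate A ⇌ catalyst intermediate B (K = 890 /M, k = 21000 /M/s, Ea = 13.0 kJ/mol, ΔH = −37.0 kJ/mol)
    catalyst intermediate B ⇌ free catalyst + product (K = 9.80 × 10⁻⁴ M, k = 4.20 /s, Ea = 76.0 kJ/mol, ΔH = −40.0 kJ/mol)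
    (constants at 25 °C)

At the end of Sunday's, the step between substrate with catalyst intermediate A and catalyst intermediate B, taken alone and both ways together, relaxes with a half-life of 0.0264 s, shorter than the 0.0868 s of the step between catalyst intermediate B and free catalyst with product, taken the same way. Both are far shorter than the 2.0 min of the run. Sunday's keeps 12% of its substrate, and its fall from 34.2% at 1.00 min gives a tail time of 56.0 s, longer than the 33.3 s reckoned. For the neighbour of Sunday's charged with 0.25 mM of substrate, the same two times give a remainder of 3.43%, and that flask keeps 3.2%.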